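**Retrosynthetic overview**

1. Target 28 comes from 27 by hydrogenolysis of four benzyl ethers, and 27 from flavone 25 by oxygenation of C3 (epoxidation of C2=C3, acid opening).
2. The strategy rests on C2 of ring C, the β-carbon of the chromone enone next to O1, which holds ring B through one aryl–heteroaryl single bond C2–C1'. Cutting this bond gives chromone 4 (free C2–H) and arylboronic acid 24.
3. 24 comes from bromide 20. Dioxane ring D is closed by CuI aryl C–O coupling of alcohol 19, and C10 and C11 come from an Evans syn-glycolate aldol of imide 10 with O-benzylvanillin 12.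
4. 4 comes from 2,4,6-trihydroxyacetophenone 1 by benzylation, enaminone formation and acid ring closure.
5. Ring order: ring C in fragment 1, ring D in fragment 2, then union of the fragments. Rings A, B and E are bought as arenes.

Key step: step 11

**Remarks**

- Labels: rings A and C are the chromone, ring B is the benzene ring of the benzodioxane, ring D is the dioxane and ring E is the guaiacyl ring. C10 carries CH2OH and C11 carries ring E; the target is (10S,11S).
- 4-(Benzyloxy)-3-methoxybenzaldehyde is assumed to be bought, so vanillin is not benzylated in the route.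
- Pivaloyl chloride, Bu2BOTf, Bu2SnO and n-BuLi are numbered and listed as reactants, because their atoms appear only in an intermediate that is not isolated.

**Route**

Step 1
Reactants: 1 2,4,6-trihydroxyacetophenone
Product: 2 1-[2,4-bis(benzyloxy)-6-hydroxyphenyl]ethan-1-one
Conditions: BnBr (2.1 equiv), K2CO3, acetone, reflux
Reagents that add atoms: benzyl bromide, BrCc1ccccc1
Why: Williamson ether synthesis; the 4-OH and one 2-OH are alkylated, while the last hydroxyl is hydrogen-bonded to the acetyl C=O and should stay free with the limited amount of benzyl bromide.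

Step 2
Reactants: 2 1-[2,4-bis(benzyloxy)-6-hydroxyphenyl]ethan-1-one
Product: 3 (E)-1-[2,4-bis(benzyloxy)-6-hydroxyphenyl]-3-(dimethylamino)prop-2-en-1-one
Conditions: Me2NCH(OMe)2, toluene, 95 °C
Reagents that add atoms: N,N-dimethylformamide dimethyl acetal, COC(OC)N(C)C
Why: Condensation of the methyl ketone with the amide acetal (enaminone formation) supplies the one carbon that becomes C2 of the chromone.

Step 3
Reactants: 3 (E)-1-[2,4-bis(benzyloxy)-6-hydroxyphenyl]-3-(dimethylamino)prop-2-en-1-one
Product: 4 5,7-bis(benzyloxy)-4H-chromen-4-one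
Conditions: conc. HCl, CH2Cl2, rt → 40 °C
Reagents that add atoms: none
Why: Acid-promoted intramolecular oxa-Michael addition of the phenol to the enaminone and loss of dimethylamine (enaminone chromone synthesis) should close ring C with C2 and C3 unsubstituted.

Step 4
Reactants: 5 4-bromo-2-iodophenol
Product: 6 2-(4-bromo-2-iodophenoxy)acetic acid
Conditions: BrCH2CO2H, NaOH, H2O, 100 °C; then HCl to pH 1
Reagents that add atoms: bromoacetic acid, OC(=O)CBr
Why: Williamson etherification of the phenoxide with bromoacetate; the phenol oxygen, para to bromine, becomes the ring-D oxygen on C10.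

Step 5
Reactants: 6 2-(4-bromo-2-iodophenoxy)acetic acid; 7 pivaloyl chloride; 8 (R)-4-benzyl-2-oxazolidinone
Product: 10 (R)-4-benzyl-3-[2-(4-bromo-2-iodophenoxy)acetyl]oxazolidin-2-one, via mixed pivalic anhydride 9 (not isolated)
Conditions: Et3N, THF, −20 °C; then LiCl, 8, −20 °C → rt
Reagents that add atoms: none
Why: N-acylation of the oxazolidinone through the mixed pivalic anhydride; the hindered pivaloyl carbonyl should direct attack to the aryloxyacetyl carbonyl.

Step 6
Reactants: 10 (R)-4-benzyl-3-[2-(4-bromo-2-iodophenoxy)acetyl]oxazolidin-2-one; 11 dibutylboron triflate; 12 4-(benzyloxy)-3-methoxybenzaldehyde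
Product: 15 (R)-4-benzyl-3-[(2R,3S)-3-[4-(benzyloxy)-3-methoxyphenyl]-2-(4-bromo-2-iodophenoxy)-3-hydroxypropanoyl]oxazolidin-2-one, via boron enolate 13 (not isolated), via boron aldolate 14 (not isolated)
Conditions: Et3N, CH2Cl2, −78 → 0 °C; then 12, −78 → 0 °C; then pH 7 buffer, MeOH, H2O2, 0 °C
Reagents that add atoms: none
Why: Evans syn-glycolate aldol; the Z boron enolate reacts through a chair Zimmerman–Traxler transition state on the enolate face away from the benzyl group of the (R)-auxiliary, which should set C2 (R) and C3 (S), the syn pair that becomes C10 (S) and C11 (S).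

Step 7
Reactants: 15 the syn-aldol imide
Product: 16 (1S,2S)-1-[4-(benzyloxy)-3-methoxyphenyl]-2-(4-bromo-2-iodophenoxy)propane-1,3-diol
Conditions: NaBH4, THF/H2O (4:1), 0 °C → rt
Reagents that add atoms: none
Why: Reductive removal of the oxazolidinone auxiliary by borohydride turns the imide carbonyl into the primary alcohol without touching either stereocentre or the aryl halides.

Step 8
Reactants: 16 the (1S,2S)-diol; 17 dibutyltin oxide
Product: 19 (1S,2S)-3-(benzyloxy)-1-[4-(benzyloxy)-3-methoxyphenyl]-2-(4-bromo-2-iodophenoxy)propan-1-ol, via stannylene acetal 18 (not isolated)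
Conditions: toluene, reflux (Dean–Stark); then BnBr, Bu4NBr, 90 °C
Reagents that add atoms: benzyl bromide, BrCc1ccccc1
Why: Regioselective stannylene acetal alkylation should benzylate the less hindered primary oxygen; this is needed because both hydroxyls of 16 are β to the aryloxy oxygen and either could close a six-membered ring in step 9.

Step 9
Reactants: 19 the primary benzyl ether with free benzylic hydroxyl
Product: 20 (2S,3S)-2-[(benzyloxy)methyl]-3-[4-(benzyloxy)-3-methoxyphenyl]-6-bromo-2,3-dihydro-1,4-benzodioxine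
Conditions: CuI (10 mol %), 1,10-phenanthroline (20 mol %), Cs2CO3, toluene, 110 °C, argon
Reagents that add atoms: none
Why: Intramolecular Ullmann-type C–O coupling of the secondary alkoxide with the aryl iodide, which reacts well before the aryl bromide, should close ring D at the aryl carbon, so both sp3 stereocentres are retained and the syn diol becomes the trans-2,3-disubstituted benzodioxane.

Step 10
Reactants: 20 the 6-bromobenzodioxane; 21 n-butyllithium
Product: 24 [(2S,3S)-2-[(benzyloxy)methyl]-3-[4-(benzyloxy)-3-methoxyphenyl]-2,3-dihydro-1,4-benzodioxin-6-yl]boronic acid, via aryllithium 22 (not isolated), via lithium triisopropoxyborate 23 (not isolated)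
Conditions: THF, −78 °C; then B(OiPr)3, −78 °C → rt; then 1 M HCl
Reagents that add atoms: triisopropyl borate, CC(C)OB(OC(C)C)OC(C)C (boron); water, O (the two hydroxyl oxygens on boron)
Why: Bromine–lithium exchange at low temperature, trapping of the aryllithium with the borate and acid hydrolysis is the classical arylboronic acid synthesis, and the ethers and both stereocentres are inert to it.

Step 11
Reactants: 4 5,7-bis(benzyloxy)-4H-chromen-4-one; 24 the benzodioxanylboronic acid
Product: 25 5,7-bis(benzyloxy)-2-[(2S,3S)-2-[(benzyloxy)methyl]-3-[4-(benzyloxy)-3-methoxyphenyl]-2,3-dihydro-1,4-benzodioxin-6-yl]-4H-chromen-4-one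
Conditions: Pd(O2CCF3)2 (10 mol %), O2 (1 atm), DMSO, 80 °C; 4 (2 equiv), 24 added in portions
Reagents that add atoms: none
Why: Transmetalation of 24 to Pd(O2CCF3)2 gives an aryl–palladium trifluoroacetate that adds syn across the C2=C3 bond of 4, the aryl group going to C2 and palladium to C3, where it is held as a C- or O-bound enolate. Equilibration through the O-bound enolate places palladium syn to the C2 hydrogen, β-hydride elimination restores C2=C3, and O2 returns the released zerovalent palladium to divalent palladium; any flavanone formed by protonolysis of the enolate should be dehydrogenated by the same Pd(O2CCF3)2/DMSO/O2 system. The closest known reaction type is the oxidative Heck (boron Heck) arylation of chromones with arylboronic acids, that is, conjugate addition under divalent palladium with dehydrogenation in the same flask. No ring is closed and no stereocentre is made; C10 and C11 are remote ether carbons and should pass through unchanged. The step needs C2 over C3 selectivity, which the polarity of the vinylogous ester secures because migratory insertion delivers the aryl group to the β-carbon next to O1, and it needs the C11–H benzylic ether on the electron-rich ring E to survive, which is why O2 is the only oxidant and a quinone co-oxidant is left out. The cheap chromone 4 is used in excess and 24 is added in portions to hold back homocoupling and protodeboronation.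

Step 12
Reactants: 25 the tetra-O-benzyl 3-deoxyflavone
Product: 27 5,7-bis(benzyloxy)-2-[(2S,3S)-2-[(benzyloxy)methyl]-3-[4-(benzyloxy)-3-methoxyphenyl]-2,3-dihydro-1,4-benzodioxin-6-yl]-3-hydroxy-4H-chromen-4-one, via flavone epoxide 26 (not isolated)
Conditions: DMDO (acetone solution), CH2Cl2, 0 °C → rt; evaporate; then p-TsOH (cat.), CH2Cl2, rt
Reagents that add atoms: dimethyldioxirane, CC1(C)OO1
Why: Dioxirane epoxidation of the C2=C3 enol-ether bond followed by acid-catalysed opening to the C2 oxocarbenium ion and loss of the C3 proton (flavone to flavonol oxidation); the two epoxide stereocentres are transient, so the diastereomer mixture converges.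

Step 13
Reactants: 27 the tetra-O-benzyl flavonol
Product: 28 2,3-dehydrosilybin B
Conditions: H2 (1 atm), 10% Pd/C, THF/MeOH, rt
Reagents that add atoms: none
Why: Catalytic hydrogenolysis should remove the three aryl benzyl ethers and the primary alkyl benzyl ether, while the ring-held secondary benzylic aryl ether C11–O and the flavonol C2=C3 bond react much more slowly, and C10 and C11 are not touched.

**Compound list**

1 | 2,4,6-trihydroxyacetophenone | CC(=O)c1c(O)cc(O)cc1O | starting material
2 | 1-[2,4-bis(benzyloxy)-6-hydroxyphenyl]ethan-1-one | CC(=O)c1c(O)cc(OCc2ccccc2)cc1OCc1ccccc1 | intermediate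
3 | (E)-1-[2,4-bis(benzyloxy)-6-hydroxyphenyl]-3-(dimethylamino)prop-2-en-1-one | CN(C)/C=C/C(=O)c1c(O)cc(OCc2ccccc2)cc1OCc1ccccc1 | intermediate
4 | 5,7-bis(benzyloxy)-4H-chromen-4-one | O=c1ccoc2cc(OCc3ccccc3)cc(OCc3ccccc3)c12 | intermediate
5 | 4-bromo-2-iodophenol | Oc1ccc(Br)cc1I | starting material
6 | 2-(4-bromo-2-iodophenoxy)acetic acid | OC(=O)COc1ccc(Br)cc1I | intermediate
7 | pivaloyl chloride | CC(C)(C)C(=O)Cl | starting material
8 | (R)-4-benzyl-2-oxazolidinone | O=C1N[C@H](Cc2ccccc2)CO1 | starting material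
9 | 2-(4-bromo-2-iodophenoxy)acetic pivalic anhydride (formed in the flask) | CC(C)(C)C(=O)OC(=O)COc1ccc(Br)cc1I | intermediate
10 | (R)-4-benzyl-3-[2-(4-bromo-2-iodophenoxy)acetyl]oxazolidin-2-one | O=C(COc1ccc(Br)cc1I)N1C(=O)OC[C@H]1Cc1ccccc1 | intermediate
11 | dibutylboron triflate, Bu2BOTf | CCCCB(CCCC)OS(=O)(=O)C(F)(F)F | starting material
12 | 4-(benzyloxy)-3-methoxybenzaldehyde (O-benzylvanillin) | COc1cc(C=O)ccc1OCc1ccccc1 | starting material
13 | (Z)-dibutylboron enolate of 10 (formed in the flask) | CCCCB(CCCC)O/C(=C\Oc1ccc(Br)cc1I)N1C(=O)OC[C@H]1Cc1ccccc1 | intermediate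
14 | O-dibutylboryl aldolate of 15 (formed in the flask) | COc1cc([C@H](OB(CCCC)CCCC)[C@H](C(=O)N2C(=O)OC[C@H]2Cc2ccccc2)Oc2ccc(Br)cc2I)ccc1OCc1ccccc1 | intermediate
15 | (R)-4-benzyl-3-[(2R,3S)-3-[4-(benzyloxy)-3-methoxyphenyl]-2-(4-bromo-2-iodophenoxy)-3-hydroxypropanoyl]oxazolidin-2-one | COc1cc([C@H](O)[C@H](C(=O)N2C(=O)OC[C@H]2Cc2ccccc2)Oc2ccc(Br)cc2I)ccc1OCc1ccccc1 | intermediate
16 | (1S,2S)-1-[4-(benzyloxy)-3-methoxyphenyl]-2-(4-bromo-2-iodophenoxy)propane-1,3-diol | COc1cc([C@H](O)[C@H](CO)Oc2ccc(Br)cc2I)ccc1OCc1ccccc1 | intermediate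
17 | dibutyltin oxide, Bu2SnO | CCCC[Sn](=O)CCCC | starting material
18 | dibutylstannylene acetal of diol 16 (formed in the flask) | COc1cc([C@@H]2O[Sn](CCCC)(CCCC)OC[C@@H]2Oc2ccc(Br)cc2I)ccc1OCc1ccccc1 | intermediate
19 | (1S,2S)-3-(benzyloxy)-1-[4-(benzyloxy)-3-methoxyphenyl]-2-(4-bromo-2-iodophenoxy)propan-1-ol | COc1cc([C@H](O)[C@H](COCc2ccccc2)Oc2ccc(Br)cc2I)ccc1OCc1ccccc1 | intermediate
20 | (2S,3S)-2-[(benzyloxy)methyl]-3-[4-(benzyloxy)-3-methoxyphenyl]-6-bromo-2,3-dihydro-1,4-benzodioxine | COc1cc([C@@H]2Oc3cc(Br)ccc3O[C@H]2COCc2ccccc2)ccc1OCc1ccccc1 | intermediate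
21 | n-butyllithium | [Li]CCCC | starting material
22 | 6-lithio derivative of 20 (formed in the flask) | COc1cc([C@@H]2Oc3cc([Li])ccc3O[C@H]2COCc2ccccc2)ccc1OCc1ccccc1 | intermediate
23 | lithium triisopropoxy(benzodioxan-6-yl)borate (formed in the flask) | COc1cc([C@@H]2Oc3cc([B-](OC(C)C)(OC(C)C)OC(C)C)ccc3O[C@H]2COCc2ccccc2)ccc1OCc1ccccc1.[Li+] | intermediate
24 | [(2S,3S)-2-[(benzyloxy)methyl]-3-[4-(benzyloxy)-3-methoxyphenyl]-2,3-dihydro-1,4-benzodioxin-6-yl]boronic acid | COc1cc([C@@H]2Oc3cc(B(O)O)ccc3O[C@H]2COCc2ccccc2)ccc1OCc1ccccc1 | intermediate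
25 | tetra-O-benzyl 3-deoxyflavone | COc1cc([C@@H]2Oc3cc(-c4cc(=O)c5c(OCc6ccccc6)cc(OCc6ccccc6)cc5o4)ccc3O[C@H]2COCc2ccccc2)ccc1OCc1ccccc1 | intermediate
26 | 2,3-epoxide of 25, both epoxide diastereomers (formed in the flask) | COc1cc([C@@H]2Oc3cc(C45OC4C(=O)c4c(OCc6ccccc6)cc(OCc6ccccc6)cc4O5)ccc3O[C@H]2COCc2ccccc2)ccc1OCc1ccccc1 | intermediate
27 | tetra-O-benzyl 3-hydroxyflavone | COc1cc([C@@H]2Oc3cc(-c4oc5cc(OCc6ccccc6)cc(OCc6ccccc6)c5c(=O)c4O)ccc3O[C@H]2COCc2ccccc2)ccc1OCc1ccccc1 | intermediate
28 | 2,3-dehydrosilybin B, (10S,11S) | COc1cc([C@@H]2Oc3cc(-c4oc5cc(O)cc(O)c5c(=O)c4O)ccc3O[C@H]2CO)ccc1O | target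

**Step count**

Total: 13 steps. Longest linear sequence: 10 steps (steps 4 to 13, from 4-bromo-2-iodophenol 5). The chromone branch (steps 1 to 3) joins at step 11.

**Steps most likely to fail**

1. Step 11 (key step). The aryl–palladium species may be consumed by homocoupling, protodeboronation or oxidation to the phenol faster than it inserts into the electron-rich 5-alkoxychromone, or the sequence may stall after protonolysis of the enolate. Fallback: a Baker–Venkataraman construction of ring C that sets out from bromide 20 and ketone 2 and comes back at 25. Bromine–lithium exchange on 20 (n-BuLi, THF, −78 °C) and quenching with CO2 should give (2S,3S)-2-[(benzyloxy)methyl]-3-[4-(benzyloxy)-3-methoxyphenyl]-2,3-dihydro-1,4-benzodioxine-6-carboxylic acid F1. Esterification with the phenol of 2 (EDC·HCl, DMAP, CH2Cl2) should give the 2-acetyl-3,5-bis(benzyloxy)phenyl ester F2. Acyl transfer with KOH in pyridine at 50 °C should give the 1,3-diketone F3, and cyclodehydration (p-TsOH, toluene, 80 °C) should close ring C to 25.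

2. Step 12. The dioxirane may oxidise the benzylic C–H bonds (C11–H and the OCH2Ph groups) or the electron-rich rings at a rate comparable to the slow epoxidation of the conjugated C2=C3 bond, and the epoxide may open along other paths than proton loss from C3. Fallback: directed metalation and oxidation, setting out from 25 and coming back at 27. Deprotonation at C3 with lithium diisopropylamide (THF, −78 °C) should give the 3-lithioflavone F4; B(OMe)3 should turn it into the lithium trimethoxy(flavon-3-yl)borate F5; oxidation with H2O2 in AcOH should give 27.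

3. Step 8. Regiocontrol in the tin-mediated alkylation may be incomplete, with benzylation at the benzylic oxygen or at both oxygens, which would leave the primary oxygen free to take part in the copper ring closure. Fallback: differentiation of the two oxygens before the auxiliary is removed, setting out from 15 and coming back at 19. Silylation of the secondary hydroxyl (TBSOTf, 2,6-lutidine, CH2Cl2, −78 °C) should give the silyl ether imide F6. LiBH4 (THF/MeOH, 0 °C) should cleave the auxiliary to the primary alcohol F7. Neutral benzylation with 2-benzyloxy-1-methylpyridinium triflate and MgO (PhCF3, 85 °C) should give the benzyl ether F8, and Bu4NF in THF should free the benzylic hydroxyl to give 19.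

**Further compounds**

F1 | step 11 | (2S,3S)-2-[(benzyloxy)methyl]-3-[4-(benzyloxy)-3-methoxyphenyl]-2,3-dihydro-1,4-benzodioxine-6-carboxylic acid | COc1cc([C@@H]2Oc3cc(C(=O)O)ccc3O[C@H]2COCc2ccccc2)ccc1OCc1ccccc1
F2 | step 11 | 2-acetyl-3,5-bis(benzyloxy)phenyl ester of F1 | COc1cc([C@@H]2Oc3cc(C(=O)Oc4cc(OCc5ccccc5)cc(OCc5ccccc5)c4C(C)=O)ccc3O[C@H]2COCc2ccccc2)ccc1OCc1ccccc1
F3 | step 11 | 1-[2,4-bis(benzyloxy)-6-hydroxyphenyl]-3-(benzodioxan-6-yl)propane-1,3-dione | COc1cc([C@@H]2Oc3cc(C(=O)CC(=O)c4c(O)cc(OCc5ccccc5)cc4OCc4ccccc4)ccc3O[C@H]2COCc2ccccc2)ccc1OCc1ccccc1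
F4 | step 12 | 3-lithio derivative of flavone 25 | COc1cc([C@@H]2Oc3cc(-c4oc5cc(OCc6ccccc6)cc(OCc6ccccc6)c5c(=O)c4[Li])ccc3O[C@H]2COCc2ccccc2)ccc1OCc1ccccc1
F5 | step 12 | lithium trimethoxy(flavon-3-yl)borate derived from 25 | COc1cc([C@@H]2Oc3cc(-c4oc5cc(OCc6ccccc6)cc(OCc6ccccc6)c5c(=O)c4[B-](OC)(OC)OC)ccc3O[C@H]2COCc2ccccc2)ccc1OCc1ccccc1.[Li+]
F6 | step 8 | O-tert-butyldimethylsilyl ether of aldol imide 15 | COc1cc([C@H](O[Si](C)(C)C(C)(C)C)[C@H](C(=O)N2C(=O)OC[C@H]2Cc2ccccc2)Oc2ccc(Br)cc2I)ccc1OCc1ccccc1
F7 | step 8 | (2S,3S)-3-[4-(benzyloxy)-3-methoxyphenyl]-2-(4-bromo-2-iodophenoxy)-3-(tert-butyldimethylsilyloxy)propan-1-ol | COc1cc([C@H](O[Si](C)(C)C(C)(C)C)[C@H](CO)Oc2ccc(Br)cc2I)ccc1OCc1ccccc1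
F8 | step 8 | primary benzyl ether of F7 | COc1cc([C@H](O[Si](C)(C)C(C)(C)C)[C@H](COCc2ccccc2)Oc2ccc(Br)cc2I)ccc1OCc1ccccc1
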